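**Strategy**

Everything rests on breaking the C10–C20 bond of the 19,20-olide. The feature exploited is that C20 on the ring-fusion carbon C10 and the C19 carbonyl on C4 stand 1,3 across ring A and are joined by the lactone oxygen, so ring B can be traced back to an arene bearing a hydroxyl at C9. In one operation, C-alkylation of the phenolate at its substituted ortho carbon C10 closes the bridging δ-lactone, relays the C4 configuration to C10 and converts ring B into a cyclohexa-2,4-dienone. The precursor is the chloromethyl ester of an (S)-5-hydroxy-1-methyltetralin-1-carboxylic acid whose C8 substituent (C17) is a silyloxymethyl group.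

Key step: step 10

**Assumptions and remarks on the chemistry**

- Labdane numbering (C1–C20) is used throughout; β is the face of rings A/B that carries C19 and C20. The target SMILES places H5, the 6-acetoxy group, the epoxide oxygen and C11 on β (rings A/B cis-fused), with C17 and the C9 oxygen on α; C13 is R.
- Stereochemical check of the key step: the tetralin quaternary carbon of 18 is (S) and maps onto C4 of the target. The closure is of the enolexo type, since the phenolate C9=C10 bond lies outside the lactone ring that forms.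
- Design improvement of the precursor: C17 is carried as CH2OTBS, not as a bare aryl methyl. It can then become the exocyclic C8=C17 unit by simple β-elimination, whereas a methyl group would need an unselective late C–H oxidation.
- The 1-phenylethylamine enantiomer in step 4 is the one whose salt with the (S)-acid is the less soluble diastereomer; a trial crystallisation settles the choice.
- C8 in 21 and 23–28 and the C9 carbinol in 23–25 are epimer mixtures and are written without configuration; both centres become sp2 before they matter.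

**Route**

Step 1
Reactants: 1 5-methoxy-1-tetralone; 2 p-toluenesulfonylmethyl isocyanide (TosMIC)
Product: 3 (±)-5-methoxy-1,2,3,4-tetrahydronaphthalene-1-carbonitrile
Conditions: TosMIC, KOtBu, DME/EtOH, 0 °C → rt
Reagents that add atoms: TosMIC, Cc1ccc(cc1)S(=O)(=O)C[N+]#[C-]
Why: The van Leusen reductive cyanation converts the aryl ketone directly into the benzylic nitrile, the new centre being racemic at this stage.

Step 2
Reactants: 3 (±)-nitrile; 4 iodomethane
Product: 5 (±)-5-methoxy-1-methyl-1,2,3,4-tetrahydronaphthalene-1-carbonitrile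
Conditions: LDA, THF, −78 °C; MeI, −78 °C → rt
Reagents that add atoms: iodomethane, CI
Why: Alkylation of the benzylic nitrile anion (SN2 on MeI) should build the quaternary carbon cleanly, still as the racemate.

Step 3
Reactants: 5 (±)-methylated nitrile; 6 water
Product: 7 (±)-5-methoxy-1-methyl-1,2,3,4-tetrahydronaphthalene-1-carboxylic acid
Conditions: KOH, ethylene glycol/H2O, 170 °C; then aq HCl
Reagents that add atoms: water, O
Why: Forcing alkaline hydrolysis is the standard way to open a hindered tertiary nitrile, and the aryl methyl ether and the non-enolisable quaternary centre should be unaffected.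

Step 4
Reactants: 7 (±)-acid; 8 1-phenylethylamine
Product: 9 1-phenylethylammonium (S)-5-methoxy-1-methyl-1,2,3,4-tetrahydronaphthalene-1-carboxylate
Conditions: 1-phenylethylamine (enantiomer chosen to crystallise with the (S)-acid), acetone, reflux → rt, recrystallise to constant rotation
Reagents that add atoms: 1-phenylethylamine, CC(N)c1ccccc1
Why: Classical resolution by diastereomeric salt crystallisation should enrich the salt of the (S)-acid and thereby fix the future C4 centre, which cannot epimerise afterwards.

Step 5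
Reactants: 9 resolved ammonium salt
Product: 10 (S)-5-hydroxy-1-methyl-1,2,3,4-tetrahydronaphthalene-1-carboxylic acid
Conditions: 48% HBr, AcOH, 110 °C
Reagents that add atoms: none
Why: Acid-mediated SN2 cleavage of the aryl methyl ether by bromide at the methyl group should free the phenol while the same acid releases the carboxylic acid from its ammonium salt.

Step 6
Reactants: 10 phenol acid; 11 formaldehyde (used as paraformaldehyde)
Product: 12 (S)-6-formyl-5-hydroxy-1-methyl-1,2,3,4-tetrahydronaphthalene-1-carboxylic acid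
Conditions: MgCl2, Et3N (excess), (CH2O)n, MeCN, reflux; aq HCl work-up
Reagents that add atoms: formaldehyde, C=O
Why: The magnesium-phenoxide-directed ortho-formylation (Casnati–Skattebøl reaction) reacts only at the single free ortho position, which installs C17 on C8 without touching the para carbon.

Step 7
Reactants: 12 salicylaldehyde acid
Product: 13 (S)-5-hydroxy-6-(hydroxymethyl)-1-methyl-1,2,3,4-tetrahydronaphthalene-1-carboxylic acid
Conditions: NaBH4, THF/MeOH, 0 °C; cold 1 M HCl to pH 3
Reagents that add atoms: none
Why: Borohydride reduction of the aryl aldehyde should give the benzylic alcohol and leave the carboxylic acid untouched.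

Step 8
Reactants: 13 diol acid; 14 tert-butyldimethylsilyl chloride
Product: 16 (S)-6-[(tert-butyldimethylsilyloxy)methyl]-5-hydroxy-1-methyl-1,2,3,4-tetrahydronaphthalene-1-carboxylic acid, via tris-silylated acid 15 (not isolated)
Conditions: TBSCl (3.3 equiv), imidazole, DMF, rt; then K2CO3, MeOH/H2O, 0 °C; pH 5 work-up
Reagents that add atoms: tert-butyldimethylsilyl chloride, CC(C)(C)[Si](C)(C)Cl
Why: Exhaustive silylation followed by mild methanolysis should cleave the labile silyl ester and aryl silyl ether selectively and keep the primary alkyl silyl ether.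

Step 9
Reactants: 16 silyloxymethyl phenol acid; 17 chloromethyl chlorosulfate
Product: 18 chloromethyl (S)-6-[(tert-butyldimethylsilyloxy)methyl]-5-hydroxy-1-methyl-1,2,3,4-tetrahydronaphthalene-1-carboxylate
Conditions: ClCH2OSO2Cl, NaHCO3, n-Bu4NHSO4, CH2Cl2/H2O, rt
Reagents that add atoms: chloromethyl chlorosulfate, ClCOS(Cl)(=O)=O
Why: Phase-transfer O-alkylation of the carboxylate (chlorosulfate as leaving group) should be selective because bicarbonate ionises the acid but not the hindered phenol.

Step 10
Reactants: 18 chloromethyl ester phenol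
Product: 20 tricyclic dienone lactone (C9 ketone; C7=C8 and C5=C6; C8–CH2OTBS; C19(=O)–O–C20 bridge from C4 to C10 on the β face), via potassium phenolate 19 (not isolated)
Conditions: KOtBu (1.05 equiv), THF/t-BuOH, 0.003 M, slow addition, −20 °C → rt, Ar, dark
Reagents that add atoms: none
Why: Proposed new method: the potassium phenolate 19 attacks the chloromethyl carbon C20 through its substituted ortho carbon C10 in an intramolecular SN2 displacement of chloride, a 6-(enolexo)-exo-tet closure of the δ-lactone ring C10–C20–O–C19–C4–C5 that Baldwin's rules favour. The closest known reaction type is the Winstein–Masamune intramolecular alkylative dearomatisation of phenolates and substituted naphtholates by tethered alkyl halides or sulfonates; the new element is the acyloxymethyl chloride, an oxygen-activated SN2 electrophile. The new quaternary centre C10 is controlled by C4, because the three-atom tether C19–O–C20 can only reach the arene face on which the pseudoaxial carboxyl sits, so C20 must end cis to C19. C-alkylation is needed over O-alkylation and is secured by ring size (O-alkylation would require an eight-membered ring), the para carbon C6 is out of reach, and C10 carries C1 so the dienone cannot return to a phenol. Solvolysis and intermolecular reaction of the chloromethyl ester are the competing processes, hence dry, dilute conditions and one equivalent of a hindered base.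

Step 11
Reactants: 20 dienone lactone
Product: 21 β,γ-unsaturated ketone lactone (C9 ketone; C5=C6 kept; C7 saturated; C8–H bearing CH2OTBS, C8 epimers)
Conditions: [(Ph3P)CuH]6 (5 mol%), PhMe2SiH, t-BuOH, toluene, rt
Reagents that add atoms: none
Why: Copper hydride catalysed conjugate reduction should deliver hydride to the accessible β-carbon C7 and not to the δ-carbon C5, which is flanked by two quaternary carbons, and t-BuOH protonates the enolate so that the silyl ether at C17 is not eliminated.

Step 12
Reactants: 21 β,γ-unsaturated ketone; 22 hydrogen peroxide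
Product: 24 6β,9-diol (H5 β; C17–OTBS; C8 and C9 epimers), via organoborane 23 (not isolated)
Conditions: BH3·THF (4 equiv), THF, 0 °C → rt; then 30% H2O2, aq NaOAc, 0 °C → rt
Reagents that add atoms: hydrogen peroxide, OO
Why: Hydroboration–oxidation adds H and B syn across C5=C6 with boron on the less substituted C6, from the β face that is screened only by the flat ester bridge while the α face carries the axial hydrogens of C1 and C3, so H5 β and 6β-OH are set together (oxidation with retention); the C9 ketone is reduced on the way and restored in step 14.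

Step 13
Reactants: 24 6β,9-diol; 14 tert-butyldimethylsilyl chloride
Product: 25 6β-silyl ether 9-ol (C6–OTBS; C17–OTBS; C9–OH free)
Conditions: TBSCl, imidazole, DMAP (cat.), DMF, rt
Reagents that add atoms: tert-butyldimethylsilyl chloride, CC(C)(C)[Si](C)(C)Cl
Why: Silylation should select the equatorial C6 hydroxyl on the convex face over the C9 hydroxyl, which is neopentylic and flanked by the quaternary C10 and the branched C8.

Step 14
Reactants: 25 mono-alcohol
Product: 26 9-ketone (6β-OTBS; C8–CH2OTBS, C8 epimers; H5 β)
Conditions: Dess–Martin periodinane, NaHCO3, CH2Cl2, rt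
Reagents that add atoms: none
Why: Dess–Martin oxidation reliably converts hindered secondary alcohols into ketones under neutral conditions that spare silyl ethers and the lactone.

Step 15
Reactants: 26 bis-silyl ketone
Product: 27 17-hydroxy 9-ketone (6β-OTBS retained)
Conditions: HF·pyridine, pyridine, THF, 0 °C
Reagents that add atoms: none
Why: Under buffered HF·pyridine a primary TBS ether is cleaved much faster than a hindered secondary one, and the weakly acidic medium avoids retro-aldol loss of formaldehyde from the β-hydroxy ketone.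

Step 16
Reactants: 27 β-hydroxy ketone
Product: 29 α-methylene ketone (C8=C17 exocyclic; C9 ketone; 6β-OTBS; H5 β), via C17 mesylate 28 (not isolated)
Conditions: MsCl, Et3N, CH2Cl2, 0 °C; then DBU, rt
Reagents that add atoms: none
Why: Mesylation followed by E1cB elimination through the C8 enolate can only give the exocyclic C8=C17 alkene and erases the undefined C8 centre.

Step 17
Reactants: 29 α-methylene ketone; 30 potassium peroxymonosulfate (Oxone)
Product: 31 8β,17-epoxy 9-ketone (epoxide oxygen β, C17 α; 6β-OTBS)
Conditions: KHSO5, acetone, NaHCO3, CH2Cl2/H2O, 0 °C → rt (dimethyldioxirane formed in situ)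
Reagents that add atoms: potassium peroxymonosulfate, [K+].OOS(=O)(=O)[O-]
Why: Electrophilic dioxirane epoxidation of the enone should occur from the β face because, in the cis-fused chair of ring B, the α face of C8=C17 is blocked by the syn-axial C1 methylene on C10 while C9 is still sp2 and carries nothing on β, which sets C8.

Step 18
Reactants: 31 epoxy ketone; 32 vinylmagnesium bromide
Product: 33 9α-hydroxy-9β-vinyl epoxy lactone
Conditions: CH2=CHMgBr, CeCl3 (anhydrous), THF, −78 °C
Reagents that add atoms: vinylmagnesium bromide, C=C[Mg]Br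
Why: Organocerium 1,2-addition should take the activated α-epoxy ketone in preference to the neopentylic lactone and attack from the β face, anti to the two α-axial groups that flank the carbonyl (C1 on C10 and C17 on C8), placing C11 β and the hydroxyl α.

Step 19
Reactants: 33 vinyl carbinol; 34 2-bromoprop-2-en-1-ol
Product: 36 allylic alcohol with the side chain C9–CH2CH2–C(=CH2)–CH2OH, via B-alkyl-9-BBN adduct 35 (not isolated)
Conditions: 9-BBN dimer, THF, rt; then Pd(dppf)Cl2 (5 mol%), AsPh3, Cs2CO3, 2-bromoprop-2-en-1-ol, DMF/H2O, rt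
Reagents that add atoms: 2-bromoprop-2-en-1-ol, OCC(Br)=C
Why: Anti-Markovnikov hydroboration of the only alkene followed by B-alkyl Suzuki–Miyaura coupling with the vinyl bromide forms the C12–C13 bond under conditions that tolerate the epoxide, lactone and free hydroxyls.

Step 20
Reactants: 36 allylic alcohol; 37 tert-butyl hydroperoxide
Product: 38 (13S)-epoxy alcohol (C13–C16 oxirane, C14 hydroxymethyl)
Conditions: Ti(OiPr)4 (10 mol%), L-(+)-diethyl tartrate (12 mol%), t-BuOOH, 4 Å MS, CH2Cl2, −20 °C
Reagents that add atoms: tert-butyl hydroperoxide, CC(C)(C)OO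
Why: Sharpless asymmetric epoxidation of a 2-substituted allylic alcohol is reagent-controlled, L-(+)-tartrate giving the (S)-oxirane as with 2-methylallyl alcohol, and catalytic loading at low temperature should keep the hindered C9 hydroxyl from opening the product.

Step 21
Reactants: 38 epoxy alcohol
Product: 39 (13R)-epoxy aldehyde (same spatial arrangement at C13)
Conditions: Dess–Martin periodinane, NaHCO3, CH2Cl2, 0 °C → rt
Reagents that add atoms: none
Why: Dess–Martin oxidation gives the aldehyde under buffered conditions, and the α-carbon is fully substituted so the stereocentre cannot epimerise.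

Step 22
Reactants: 39 epoxy aldehyde; 40 dimethyl (1-diazo-2-oxopropyl)phosphonate
Product: 41 (13S)-2-ethynyl oxirane (terminal alkyne C14≡C15 on C13)
Conditions: dimethyl (1-diazo-2-oxopropyl)phosphonate, K2CO3, MeOH, 0 °C → rt
Reagents that add atoms: dimethyl (1-diazo-2-oxopropyl)phosphonate, COP(=O)(OC)C(=[N+]=[N-])C(C)=O
Why: The Seyferth–Gilbert homologation in its Ohira–Bestmann form converts a non-enolisable aldehyde into the terminal alkyne under mild carbonate conditions that the hindered lactone and both epoxides should survive.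

Step 23
Reactants: 41 epoxy alkyne
Product: 42 spiro-tetrahydrofuran (9α,13-ether; C13 bearing ethynyl and CH2OH; 13R)
Conditions: CSA (10 mol%), CH2Cl2, 0 °C
Reagents that add atoms: none
Why: Acid-catalysed 5-exo-tet opening of the oxirane by the C9 hydroxyl at the more substituted carbon proceeds with inversion and so sets C13, while the 8,17-epoxide is deactivated by the adjacent C9 oxygen and has no internal nucleophile in reach.

Step 24
Reactants: 42 alkynol
Product: 43 6-O-TBS spiro-dihydrofuran (C14=C15 enol ether; C15–O–C16)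
Conditions: Mo(CO)6 (30 mol%), Et3N, Et2O, hν (350 nm), rt
Reagents that add atoms: none
Why: Molybdenum-carbonyl catalysed cycloisomerisation of a but-3-yn-1-ol via the metal vinylidene gives the 2,3-dihydrofuran by endo O–C15 bond formation under basic conditions that spare the epoxide and the new enol ether.

Step 25
Reactants: 43 silyl ether; 44 acetic anhydride
Product: 46 target compound CNP0173713.1, via C6 alcohol 45 (not isolated)
Conditions: TBAF, THF, 0 °C → rt; then Ac2O, Et3N, DMAP, rt
Reagents that add atoms: acetic anhydride, CC(=O)OC(C)=O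
Why: Fluoride desilylation followed by DMAP-catalysed acetylation keeps the medium basic throughout, so the acid-labile spiro enol ether and the epoxide should survive and no stereocentre is touched.

**Compound list**

1 | 5-methoxy-1-tetralone | COc1cccc2C(=O)CCCc12 | starting material
2 | p-toluenesulfonylmethyl isocyanide | Cc1ccc(cc1)S(=O)(=O)C[N+]#[C-] | starting material
3 | (±)-5-methoxy-1,2,3,4-tetrahydronaphthalene-1-carbonitrile | COc1cccc2C(C#N)CCCc12 | intermediate
4 | iodomethane | CI | starting material
5 | (±)-5-methoxy-1-methyl-1,2,3,4-tetrahydronaphthalene-1-carbonitrile | COc1cccc2c1CCCC2(C)C#N | intermediate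
6 | water | O | starting material
7 | (±)-5-methoxy-1-methyl-1,2,3,4-tetrahydronaphthalene-1-carboxylic acid | COc1cccc2c1CCCC2(C)C(=O)O | intermediate
8 | 1-phenylethylamine (one enantiomer; amine stereochemistry not shown here, in salt 9 or in step 4) | CC(N)c1ccccc1 | starting material
9 | 1-phenylethylammonium (S)-5-methoxy-1-methyltetralin-1-carboxylate | COc1cccc2c1CCC[C@]2(C)C(=O)[O-].CC([NH3+])c1ccccc1 | intermediate
10 | (S)-5-hydroxy-1-methyl-1,2,3,4-tetrahydronaphthalene-1-carboxylic acid | Oc1cccc2c1CCC[C@]2(C)C(=O)O | intermediate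
11 | formaldehyde (as paraformaldehyde) | C=O | starting material
12 | (S)-6-formyl-5-hydroxy-1-methyltetralin-1-carboxylic acid | O=Cc1ccc2c(c1O)CCC[C@]2(C)C(=O)O | intermediate
13 | (S)-5-hydroxy-6-(hydroxymethyl)-1-methyltetralin-1-carboxylic acid | OCc1ccc2c(c1O)CCC[C@]2(C)C(=O)O | intermediate
14 | tert-butyldimethylsilyl chloride | CC(C)(C)[Si](C)(C)Cl | starting material
15 | tris-silylated acid (silyl ester, aryl silyl ether, alkyl silyl ether; not isolated) | CC(C)(C)[Si](C)(C)OCc1ccc2c(c1O[Si](C)(C)C(C)(C)C)CCC[C@]2(C)C(=O)O[Si](C)(C)C(C)(C)C | intermediate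
16 | (S)-6-[(tert-butyldimethylsilyloxy)methyl]-5-hydroxy-1-methyltetralin-1-carboxylic acid | CC(C)(C)[Si](C)(C)OCc1ccc2c(c1O)CCC[C@]2(C)C(=O)O | intermediate
17 | chloromethyl chlorosulfate | ClCOS(Cl)(=O)=O | starting material
18 | chloromethyl (S)-6-[(tert-butyldimethylsilyloxy)methyl]-5-hydroxy-1-methyltetralin-1-carboxylate (key-step precursor) | CC(C)(C)[Si](C)(C)OCc1ccc2c(c1O)CCC[C@]2(C)C(=O)OCCl | intermediate
19 | potassium phenolate of 18 (not isolated) | CC(C)(C)[Si](C)(C)OCc1ccc2c(c1[O-])CCC[C@]2(C)C(=O)OCCl.[K+] | intermediate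
20 | tricyclic dienone lactone (C9=O, C7=C8, C5=C6, C8–CH2OTBS, 19,20-olide; key-step product) | O=C1C(CO[Si](C)(C)C(C)(C)C)=CC=C2[C@]13CCC[C@]2(C)C(=O)OC3 | intermediate
21 | β,γ-unsaturated ketone lactone (C9=O, C5=C6, C8–H with CH2OTBS, C8 epimers) | O=C1C(CO[Si](C)(C)C(C)(C)C)CC=C2[C@]13CCC[C@]2(C)C(=O)OC3 | intermediate
22 | hydrogen peroxide | OO | starting material
23 | organoborane (C6β–BH2, C9–O–BH2; not isolated) | B[C@@H]1CC(CO[Si](C)(C)C(C)(C)C)C(OB)[C@]23CCC[C@](C)(C(=O)OC2)[C@@H]13 | intermediate
24 | 6β,9-diol (H5 β, C17–OTBS, C8/C9 epimers) | O[C@@H]1CC(CO[Si](C)(C)C(C)(C)C)C(O)[C@]23CCC[C@](C)(C(=O)OC2)[C@@H]13 | intermediate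
25 | 6β-OTBS 9-ol | CC(C)(C)[Si](C)(C)O[C@@H]1CC(CO[Si](C)(C)C(C)(C)C)C(O)[C@]23CCC[C@](C)(C(=O)OC2)[C@@H]13 | intermediate
26 | 6β-OTBS 9-ketone (C17–OTBS, C8 epimers) | CC(C)(C)[Si](C)(C)O[C@@H]1CC(CO[Si](C)(C)C(C)(C)C)C(=O)[C@]23CCC[C@](C)(C(=O)OC2)[C@@H]13 | intermediate
27 | 17-hydroxy 9-ketone (6β-OTBS) | CC(C)(C)[Si](C)(C)O[C@@H]1CC(CO)C(=O)[C@]23CCC[C@](C)(C(=O)OC2)[C@@H]13 | intermediate
28 | C17 mesylate (not isolated) | CC(C)(C)[Si](C)(C)O[C@@H]1CC(COS(C)(=O)=O)C(=O)[C@]23CCC[C@](C)(C(=O)OC2)[C@@H]13 | intermediate
29 | α-methylene ketone (C8=C17, C9=O, 6β-OTBS) | CC(C)(C)[Si](C)(C)O[C@@H]1CC(=C)C(=O)[C@]23CCC[C@](C)(C(=O)OC2)[C@@H]13 | intermediate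
30 | potassium peroxymonosulfate (Oxone) | [K+].OOS(=O)(=O)[O-] | starting material
31 | 8β,17-epoxy 9-ketone | CC(C)(C)[Si](C)(C)O[C@@H]1C[C@@]2(CO2)C(=O)[C@]23CCC[C@](C)(C(=O)OC2)[C@@H]13 | intermediate
32 | vinylmagnesium bromide | C=C[Mg]Br | starting material
33 | 9α-hydroxy-9β-vinyl epoxy lactone | CC(C)(C)[Si](C)(C)O[C@@H]1C[C@@]2(CO2)[C@](O)(C=C)[C@]23CCC[C@](C)(C(=O)OC2)[C@@H]13 | intermediate
34 | 2-bromoprop-2-en-1-ol | OCC(Br)=C | starting material
35 | B-alkyl-9-BBN adduct at C12 (not isolated) | CC(C)(C)[Si](C)(C)O[C@@H]1C[C@@]2(CO2)[C@](O)(CCB4C5CCCC4CCC5)[C@]23CCC[C@](C)(C(=O)OC2)[C@@H]13 | intermediate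
36 | allylic alcohol (C9–CH2CH2–C(=CH2)–CH2OH) | CC(C)(C)[Si](C)(C)O[C@@H]1C[C@@]2(CO2)[C@](O)(CCC(=C)CO)[C@]23CCC[C@](C)(C(=O)OC2)[C@@H]13 | intermediate
37 | tert-butyl hydroperoxide | CC(C)(C)OO | starting material
38 | (13S)-epoxy alcohol | CC(C)(C)[Si](C)(C)O[C@@H]1C[C@@]2(CO2)[C@](O)(CC[C@@]4(CO4)CO)[C@]23CCC[C@](C)(C(=O)OC2)[C@@H]13 | intermediate
39 | (13R)-epoxy aldehyde | CC(C)(C)[Si](C)(C)O[C@@H]1C[C@@]2(CO2)[C@](O)(CC[C@@]4(CO4)C=O)[C@]23CCC[C@](C)(C(=O)OC2)[C@@H]13 | intermediate
40 | dimethyl (1-diazo-2-oxopropyl)phosphonate | COP(=O)(OC)C(=[N+]=[N-])C(C)=O | starting material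
41 | (13S)-2-ethynyl oxirane | CC(C)(C)[Si](C)(C)O[C@@H]1C[C@@]2(CO2)[C@](O)(CC[C@@]4(CO4)C#C)[C@]23CCC[C@](C)(C(=O)OC2)[C@@H]13 | intermediate
42 | spiro-tetrahydrofuran alkynol (13R; C13 ethynyl and CH2OH) | CC(C)(C)[Si](C)(C)O[C@@H]1C[C@@]2(CO2)[C@]2(CC[C@](CO)(C#C)O2)[C@]23CCC[C@](C)(C(=O)OC2)[C@@H]13 | intermediate
43 | 6-O-TBS spiro-dihydrofuran | CC(C)(C)[Si](C)(C)O[C@@H]1C[C@@]2(CO2)[C@]2(CC[C@]3(C=COC3)O2)[C@]23CCC[C@](C)(C(=O)OC2)[C@@H]13 | intermediate
44 | acetic anhydride | CC(=O)OC(C)=O | starting material
45 | C6 alcohol (6-deacetyl target; not isolated) | O[C@@H]1C[C@@]2(CO2)[C@]2(CC[C@]3(C=COC3)O2)[C@]23CCC[C@](C)(C(=O)OC2)[C@@H]13 | intermediate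
46 | CNP0173713.1 | CC(=O)O[C@@H]1C[C@@]2(CO2)[C@]2(CC[C@]3(C=COC3)O2)[C@]23CCC[C@](C)(C(=O)OC2)[C@@H]13 | target

**Step count**

Total steps: 25. Longest linear sequence: 25 steps (1 → 46); all other inputs are commercial reagents.

**Steps most likely to fail, with fallbacks**

1. Step 10 (the proposed new method). What may go wrong: intermolecular O-alkylation or oligomerisation and solvolysis of the chloromethyl ester may outrun the ring closure, which first needs the ester to rotate into its s-trans form. The fallback uses only known chemistry, sets out from salt 9 and returns to the route at ketone 21. Acidification of 9 frees (S)-5-methoxy-1-methyltetralin-1-carboxylic acid F1. Birch reduction (Li, NH3, t-BuOH) and aqueous HCl hydrolysis with isomerisation should give the conjugated enone acid F2 (C9 ketone, C5=C10). MeI/K2CO3 gives the methyl ester F3. KOtBu/t-BuOH with a controlled amount of formaldehyde forms the extended dienolate by deprotonation at C6; its reversible aldol addition at the α-carbon C10 is funnelled by lactonisation of the cis adduct onto the ester, giving the deconjugated keto lactone F4 (C5=C6). LDA and formaldehyde then hydroxymethylate C8, the only enolisable position, to give hydroxymethyl ketone F5, and TBSCl/imidazole converts F5 into 21.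

2. Step 12. What may go wrong: borane may not discriminate well enough between the two faces of C5=C6, and slow lactone reduction may compete. The fallback sets out from dienone 20 and returns at ketone 26. Hydrogenation of the γ,δ-alkene over Pd/C in pyridine, where the catalyst surface binds the flatter lactone face, should give the cis-fused enone F6. TBSOTf/Et3N gives the extended silyl dienol ether F7. Vinylogous Rubottom oxidation with dimethyldioxirane attacks C6 from the convex β face and gives the 6β-hydroxy enone F8. TBSCl/imidazole gives the silyl ether F9, and conjugate reduction with [(Ph3P)CuH]6/PhMe2SiH/t-BuOH gives 26 without any redox detour at C9.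

3. Step 23. What may go wrong: partial ionisation at the propargylic tertiary carbon would erode inversion at C13, and the acid may also open the 8,17-epoxide. The fallback closes the ring before the alkyne exists and exchanges the roles of the two C13 arms; it sets out from allylic alcohol 36 and returns at C6 alcohol 45. Sharpless epoxidation with D-(−)-diethyl tartrate gives the C13-epimeric epoxy alcohol F10. TBSCl/imidazole gives the silyl ether F11. CSA closes the tetrahydrofuran at a purely alkyl tertiary oxirane carbon with inversion, giving F12, which carries CH2OTBS (the future C16) and CH2OH (the future C14). Dess–Martin oxidation gives aldehyde F13 and Ohira–Bestmann homologation gives alkyne F14. TBAF removes both silyl groups to give diol alkyne F15, and Mo(CO)6/Et3N cycloisomerisation gives 45, which is acetylated as in step 25.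

**Further compounds**

F1 | step 10 | (S)-5-methoxy-1-methyltetralin-1-carboxylic acid | COc1cccc2c1CCC[C@]2(C)C(=O)O
F2 | step 10 | (S)-1-methyl-5-oxo-1,2,3,4,5,6,7,8-octahydronaphthalene-1-carboxylic acid | O=C1CCCC2=C1CCC[C@]2(C)C(=O)O
F3 | step 10 | methyl ester of F2 | O=C1CCCC2=C1CCC[C@]2(C)C(=O)OC
F4 | step 10 | keto lactone (C9=O, C5=C6, C8 unsubstituted, 19,20-olide) | O=C1CCC=C2[C@]13CCC[C@]2(C)C(=O)OC3
F5 | step 10 | 8-(hydroxymethyl) keto lactone (C8 epimers) | O=C1C(CO)CC=C2[C@]13CCC[C@]2(C)C(=O)OC3
F6 | step 12 | cis-fused enone (H5 β, C7=C8, C9=O, C8–CH2OTBS) | C1C=C(CO[Si](C)(C)C(C)(C)C)C(=O)[C@]23CCC[C@](C)(C(=O)OC2)[C@@H]13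
F7 | step 12 | silyl dienol ether (C6=C7, C8=C9–OTBS) | C1=CC(CO[Si](C)(C)C(C)(C)C)=C(O[Si](C)(C)C(C)(C)C)[C@]23CCC[C@](C)(C(=O)OC2)[C@@H]13
F8 | step 12 | 6β-hydroxy enone | O[C@@H]1C=C(CO[Si](C)(C)C(C)(C)C)C(=O)[C@]23CCC[C@](C)(C(=O)OC2)[C@@H]13
F9 | step 12 | 6β-OTBS enone | CC(C)(C)[Si](C)(C)O[C@@H]1C=C(CO[Si](C)(C)C(C)(C)C)C(=O)[C@]23CCC[C@](C)(C(=O)OC2)[C@@H]13
F10 | step 23 | C13-epimeric epoxy alcohol (from D-(−)-tartrate) | CC(C)(C)[Si](C)(C)O[C@@H]1C[C@@]2(CO2)[C@](O)(CC[C@]4(CO4)CO)[C@]23CCC[C@](C)(C(=O)OC2)[C@@H]13
F11 | step 23 | silyl ether of F10 | CC(C)(C)[Si](C)(C)O[C@@H]1C[C@@]2(CO2)[C@](O)(CC[C@]4(CO4)CO[Si](C)(C)C(C)(C)C)[C@]23CCC[C@](C)(C(=O)OC2)[C@@H]13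
F12 | step 23 | spiro-tetrahydrofuran with C13 CH2OTBS and CH2OH | CC(C)(C)[Si](C)(C)O[C@@H]1C[C@@]2(CO2)[C@]2(CC[C@](CO[Si](C)(C)C(C)(C)C)(CO)O2)[C@]23CCC[C@](C)(C(=O)OC2)[C@@H]13
F13 | step 23 | C14 aldehyde | CC(C)(C)[Si](C)(C)O[C@@H]1C[C@@]2(CO2)[C@]2(CC[C@](CO[Si](C)(C)C(C)(C)C)(C=O)O2)[C@]23CCC[C@](C)(C(=O)OC2)[C@@H]13
F14 | step 23 | bis-silyl alkyne | CC(C)(C)[Si](C)(C)O[C@@H]1C[C@@]2(CO2)[C@]2(CC[C@](CO[Si](C)(C)C(C)(C)C)(C#C)O2)[C@]23CCC[C@](C)(C(=O)OC2)[C@@H]13
F15 | step 23 | diol alkyne (C6–OH, C16–OH) | O[C@@H]1C[C@@]2(CO2)[C@]2(CC[C@](CO)(C#C)O2)[C@]23CCC[C@](C)(C(=O)OC2)[C@@H]13
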